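**Retrosynthetic overview**
1. The C-3 prenyl group (benzaldehyde numbering: CHO C-1, aroyl C-2) comes by [3,3] shift from a 4-O-(1,1-dimethylallyl) ether; the key disconnection is that aryl C–O bond, made from isoprene and the most acidic phenol.
2. The tetraphenol keto-aldehyde comes from its tetramethyl ether (BBr3), and the CHO from a benzylic CH2OH.
3. The benzophenone C–C bond comes from 2,6-dimethoxy-4-methylphenyllithium and 4,6-dimethoxyphthalide; the lactone supplies both the ketone carbon and the future CHO carbon.
4. The phthalide comes from 3,5-dimethoxybenzoic acid and formaldehyde; the aryllithium from 3,5-dimethoxytoluene.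
5. Both benzene rings are bought; the only ring made is the γ-lactone (step 1), opened again in step 2.

Assumption: the target has no stereocentre and no stereogenic double bond, so it is achiral and "single enantiomer" requires no stereocontrol.

**Step 1**
Reactants: 1 3,5-dimethoxybenzoic acid; 2 formaldehyde (as paraformaldehyde)
Product: 4 4,6-dimethoxyphthalide (4,6-dimethoxy-2-benzofuran-1(3H)-one), via chloromethyl acid 3 (not isolated)
Conditions: (CH2O)n, conc. HCl, AcOH, 80 °C
Reagents that add atoms: none
Why: Blanc chloromethylation at C-2 (ortho to CO2H, ortho/para to the two OMe groups; the site between the OMe groups is more hindered), after which the benzylic chloride is trapped by the neighbouring acid to close the γ-lactone.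

**Step 2**
Reactants: 5 3,5-dimethoxytoluene; 4 4,6-dimethoxyphthalide
Product: 8 [2-(hydroxymethyl)-3,5-dimethoxyphenyl](2,6-dimethoxy-4-methylphenyl)methanone (open form of the lactol), via aryllithium 6 (not isolated), via lithium alkoxide 7 (not isolated)
Conditions: n-BuLi, THF, 0 °C to rt; then 4, THF, −78 to −20 °C; then H2O
Reagents that add atoms: none
Why: Directed ortho-metalation between the two OMe groups gives the 2,6-dimethoxyaryllithium, which adds once to the lactone carbonyl with ring opening (acyl substitution); the hindered diaryl ketone resists a second addition.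

**Step 3**
Reactants: 8 keto alcohol
Product: 9 2-(2,6-dimethoxy-4-methylbenzoyl)-4,6-dimethoxybenzaldehyde
Conditions: Dess–Martin periodinane, CH2Cl2, rt
Reagents that add atoms: none
Why: Dess–Martin oxidation of the primary benzylic alcohol (reacting through the open hydroxy-ketone form) gives the aldehyde without touching the ketone or the aryl ethers.

**Step 4**
Reactants: 9 tetramethyl keto aldehyde
Product: 10 2-(2,6-dihydroxy-4-methylbenzoyl)-4,6-dihydroxybenzaldehyde
Conditions: BBr3 (8 equiv), CH2Cl2, −78 °C to rt; then ice/H2O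
Reagents that add atoms: none
Why: BBr3 cleavage of all four aryl methyl ethers is done before any acid-sensitive prenyl group is present; the product is expected as the chelated hydroxy-aldehyde in equilibrium with its seven-membered lactol.

**Step 5**
Reactants: 10 tetraphenol keto aldehyde; 11 isoprene
Product: 12 2-(2,6-dihydroxy-4-methylbenzoyl)-6-hydroxy-4-[(2-methylbut-3-en-2-yl)oxy]benzaldehyde
Conditions: Pd2(dba)3 (2.5 mol %), DPEphos (6 mol %), isoprene (5 equiv), THF, 25 °C
Reagents that add atoms: none
Why: Proposed new method: Pd(0)-catalysed Markovnikov hydro-aryloxylation of isoprene, in which the most acidic phenol (4-OH, para to CHO, pKa about 7; the other three OH groups are chelated to a carbonyl) protonates Pd(0)-bound isoprene to give a [(η3-1,1-dimethylallyl)Pd]+ ArO− ion pair that collapses by C–O bond formation at the tertiary terminus, so the proton donor is also the nucleophile and only O-4 is etherified; the closest known reactions are Pd–H-catalysed (reverse) prenylation of indoles with isoprene and Tsuji–Trost O-(1,1-dimethylallyl)ation of phenols with tertiary allylic carbonates.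

**Step 6**
Reactants: 12 4-O-(1,1-dimethylallyl) ether
Product: 15 2-(2,6-dihydroxy-4-methylbenzoyl)-4,6-dihydroxy-3-(3-methylbut-2-en-1-yl)benzaldehyde (target), via tris-TMS ether 13 (not isolated), via tetrakis-TMS ether 14 (not isolated)
Conditions: BSA (6 equiv), PhNEt2, 120 °C; then aq. citric acid, THF, rt
Reagents that add atoms: none
Why: Aromatic Claisen rearrangement ([3,3]) of the aryl 1,1-dimethylallyl ether delivers the unbranched prenyl group to an ortho carbon; silylation in situ removes the 6-OH···O=CH chelate that would send the group to C-5 (as in 4-allyloxy-2-hydroxybenzaldehydes), so the meta O-silyl donor and the meta aroyl acceptor should both direct it to C-3 (para position blocked by CHO), and the silyl ethers come off on acidic work-up.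

**Compound list**
1 | 3,5-dimethoxybenzoic acid | COc1cc(OC)cc(C(=O)O)c1 | starting material
2 | formaldehyde | C=O | starting material
3 | 2-(chloromethyl)-3,5-dimethoxybenzoic acid | ClCc1c(OC)cc(OC)cc1C(=O)O | intermediate
4 | 4,6-dimethoxyphthalide | O=C1OCc2c(OC)cc(OC)cc12 | intermediate
5 | 3,5-dimethoxytoluene | COc1cc(C)cc(OC)c1 | starting material
6 | 2,6-dimethoxy-4-methylphenyllithium | [Li]c1c(OC)cc(C)cc1OC | intermediate
7 | lithium alkoxide of 8 | [Li+].[O-]Cc1c(OC)cc(OC)cc1C(=O)c1c(OC)cc(C)cc1OC | intermediate
8 | [2-(hydroxymethyl)-3,5-dimethoxyphenyl](2,6-dimethoxy-4-methylphenyl)methanone | OCc1c(OC)cc(OC)cc1C(=O)c1c(OC)cc(C)cc1OC | intermediate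
9 | 2-(2,6-dimethoxy-4-methylbenzoyl)-4,6-dimethoxybenzaldehyde | O=Cc1c(OC)cc(OC)cc1C(=O)c1c(OC)cc(C)cc1OC | intermediate
10 | 2-(2,6-dihydroxy-4-methylbenzoyl)-4,6-dihydroxybenzaldehyde | O=Cc1c(O)cc(O)cc1C(=O)c1c(O)cc(C)cc1O | intermediate
11 | isoprene | C=CC(C)=C | starting material
12 | 2-(2,6-dihydroxy-4-methylbenzoyl)-6-hydroxy-4-[(2-methylbut-3-en-2-yl)oxy]benzaldehyde | O=Cc1c(O)cc(OC(C)(C)C=C)cc1C(=O)c1c(O)cc(C)cc1O | intermediate
13 | tris(trimethylsilyl) ether of 12 | O=Cc1c(O[Si](C)(C)C)cc(OC(C)(C)C=C)cc1C(=O)c1c(O[Si](C)(C)C)cc(C)cc1O[Si](C)(C)C | intermediate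
14 | tetrakis(trimethylsilyl) ether of 15 | CC(C)=CCc1c(O[Si](C)(C)C)cc(O[Si](C)(C)C)c(C=O)c1C(=O)c1c(O[Si](C)(C)C)cc(C)cc1O[Si](C)(C)C | intermediate
15 | 2-(2,6-dihydroxy-4-methylbenzoyl)-4,6-dihydroxy-3-(3-methylbut-2-en-1-yl)benzaldehyde | CC(C)=CCc1c(O)cc(O)c(C=O)c1C(=O)c1c(O)cc(C)cc1O | target

**Totals**
Total steps: 6. Longest linear sequence: 6 (1 → 4 → 8 → 9 → 10 → 12 → 15); arene 5 enters at step 2 without prior steps.

**Steps most likely to fail**

Step 5 (the proposed new reaction). Risks are isoprene telomerisation, the linear O-prenyl ether, and Pd-mediated re-ionisation leading to C-prenylation. Fallback with known chemistry: starting from 10, alkylate the same 4-OH with 3-chloro-3-methylbut-1-yne (CuCl2 cat., DBU, MeCN, 0 °C) to give the 1,1-dimethylpropargyl ether F1, then semi-hydrogenate the alkyne (H2, Lindlar catalyst, quinoline, EtOAc) to rejoin the route at 12.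

Step 6 (regiochemistry of the shift, C-3 against C-5). The C-3 preference rests on substituent-effect arguments, not on a direct precedent for this crowded position. Fallback that fixes the site by a halogen: starting from 4, NBS (MeCN, rt) brominates the position ortho to the lactone carbonyl to give 7-bromo-4,6-dimethoxyphthalide F2. Aryllithium 6, used as its organocerium reagent to suppress Br/Li exchange, then gives the bromo keto alcohol F3. Dess–Martin oxidation gives the bromo keto aldehyde F4, and BBr3 gives the bromo tetraphenol F5. Stille coupling with tributyl(3-methylbut-2-en-1-yl)stannane (Pd(PPh3)4, LiCl, DMF, 80 °C) comes back to the route at 15.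

Step 4 (fourfold demethylation next to an aldehyde). The ether para to CHO is the slowest, and the keto aldehyde may not tolerate long exposure to BBr3. Fallback in two mechanistically different stages: starting from 9, sodium ethanethiolate (DMF, 100 °C) removes the methyl para to CHO by SN2 to give 2-(2,6-dimethoxy-4-methylbenzoyl)-4-hydroxy-6-methoxybenzaldehyde F6. BCl3 (CH2Cl2, −78 to 0 °C) then cleaves the three ethers ortho to a carbonyl by chelation and rejoins the route at 10; any extra thiolate demethylation also leads to 10.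

**Further compounds**
F1 | step 5 | 2-(2,6-dihydroxy-4-methylbenzoyl)-6-hydroxy-4-[(2-methylbut-3-yn-2-yl)oxy]benzaldehyde | O=Cc1c(O)cc(OC(C)(C)C#C)cc1C(=O)c1c(O)cc(C)cc1O
F2 | step 6 | 7-bromo-4,6-dimethoxyphthalide | O=C1OCc2c(OC)cc(OC)c(Br)c12
F3 | step 6 | [2-bromo-6-(hydroxymethyl)-3,5-dimethoxyphenyl](2,6-dimethoxy-4-methylphenyl)methanone | OCc1c(OC)cc(OC)c(Br)c1C(=O)c1c(OC)cc(C)cc1OC
F4 | step 6 | 3-bromo-2-(2,6-dimethoxy-4-methylbenzoyl)-4,6-dimethoxybenzaldehyde | O=Cc1c(OC)cc(OC)c(Br)c1C(=O)c1c(OC)cc(C)cc1OC
F5 | step 6 | 3-bromo-2-(2,6-dihydroxy-4-methylbenzoyl)-4,6-dihydroxybenzaldehyde | O=Cc1c(O)cc(O)c(Br)c1C(=O)c1c(O)cc(C)cc1O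
F6 | step 4 | 2-(2,6-dimethoxy-4-methylbenzoyl)-4-hydroxy-6-methoxybenzaldehyde | O=Cc1c(OC)cc(O)cc1C(=O)c1c(OC)cc(C)cc1OC
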